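1. I have 5 questions about 4 flasks, and the problem stands here.

| flask | substrate | coupling partner | remark | time |
|---|---|---|---|---|
| north-east | 0.022 M | 0.088 M | run made earlier |  |
| east | 0.031 M | 0.088 M | run made earlier |  |
| north-west | 0.048 M | 0.088 M | run made earlier |  |
| theta | 0.022 M | 0.0880 M (in portions, 5, over 4.0 d) | first portion at the start, last at 4.0 d | 10 d |
| gamma | 0.022 M | 0.0880 M | everything together at the start | 10 d |
| epsilon | 0.022 M | 0.0880 M (fed, over 4.0 d) | all else is in the flask from the start; the feed brings no volume worth counting | 10 d |
| zeta | 0.022 M (fed, over 4.0 d) | 0.0880 M | all else is in the flask from the start; the feed brings no volume worth counting | 10 d |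

| run | time / d | single product / % |
|---|---|---|
| north-east | 0.417 | 10.5 |
| north-east | 1.25 | 14.8 |
| north-east | 2.00 | 15.1 |
| north-east | 3.00 | 16.3 |
| north-east | 5.00 | 15.3 |
| north-east | 6.00 | 15.0 |
| east | 0.833 | 13.1 |
| east | 2.50 | 14.7 |
| east | 4.00 | 13.9 |
| east | 6.00 | 12.9 |
| east | 10.0 | 11.5 |
| east | 12.0 | 9.5 |
| north-west | 2.08 | 12.3 |
| north-west | 4.00 | 13.3 |
| north-west | 6.00 | 11.8 |
| north-west | 8.00 | 10.2 |
| north-west | 10.0 | 9.6 |
| north-west | 12.0 | 8.8 |

(each reading ± 0.5 percentage points)

- the analysis behind the earlier runs scatters by 0.5 percentage points, standard deviation

1. the flask with the highest amount of single product, in percent of the substrate charged ("all alike" if they lie within 1.5 percentage points) (theta / gamma / epsilon / zeta / all alike)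
2. final single product, as a percentage of the substrate charged, in theta
3. final single product, as a percentage of the substrate charged, in gamma
4. final single product, as a percentage of the substrate charged, in epsilon
5. final single product, as a percentage of the substrate charged, in zeta

2. The highest reading falls as the substrate charge rises: the north-east run peaks at 16.3% and the north-west run at 13.3%, lower, with each reading scattering by 0.5 percentage points. I read this as a rival step that gains on the coupling step as substrate rises, a falling selectivity. The fall of peak share per unit of substrate level, the dilution gain 1.15 M⁻¹, measures it, with the share as a fraction.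

3. After its peak, single product fades in the east run at 0.0460 d⁻¹. Gamma has the north-east recipe, so I fade that peak from 3.00 d to 10 d and get 11.8%.

4. In zeta, my first round takes the standing substrate level as nil, which gives a peak of 18.8%. The second round puts a level back in. The north-east run reaches its highest reading at 3.00 d, and I take that time as a rough lifetime of substrate. During the feed the level climbs from nil towards feed rate times lifetime, so I take half of that as its mean, 0.00825 M, and the peak is 17.9%. The feed delays zeta by half its time, so I reckon 14.2%, above gamma by more than the margin of 1.5 points. I commit to zeta.

5. The forecast differs: all alike, with 13.3%, 13%, 13.3% and 13.8% for theta, gamma, epsilon and zeta, on the ground “It looks like a fixed split or an equilibrium”.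

6. The equations are these.

    single product ⇌ isomer of the product (K = 1.60, k = 0.0679 h⁻¹)
    substrate + coupling partner → single product + released group (k = 0.197 M⁻¹ h⁻¹)
    2 substrate → self-condensation product (k = 0.414 M⁻¹ h⁻¹)
    coupling partner + single product → over-reaction product (k = 0.0672 M⁻¹ h⁻¹)
    coupling partner + double product → triple product + released group (k = 0.0101 M⁻¹ h⁻¹)
    coupling partner + single product → double product + released group (k = 0.0676 M⁻¹ h⁻¹)

7. The flasks end at 9.56%, 11.8%, 9.12% and 15.5% in the same order, so zeta stands highest. Zeta holds 23.6% of its substrate as self-condensation product at 10.0 d, less than the 33.1% in gamma. In epsilon, I take the partner at about half its charge during the feed, which counts like twice the substrate level. The dilution gain then gives a peak of 13.8%, which fades to 10.9%, above the 9.12% that epsilon holds.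

The numbers in the tables are calculated with made-up constants; scatter was added.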